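**Plan**

- Retrosynthesis: the two acyl groups come off first (C1–CO of ring A back to a C6 ester beside a C1 bromide, C5′–CO of ring B back to C5′–H). Ring A is then cut at C5–C6, C3–C4 and C1–C6 into a siloxyalkyne (C4, C5, with C7 attached) and a 2-prenyl-3-siloxycyclobutenone (C6, C3, C2, C1). C7–C1′ is cut last, by a propargylic substitution.
- Enabling feature: ring A (C1–C6) is a fully substituted benzene with oxygen on C2, C4, C6 and carbon on C3, C5. A siloxyalkyne and a siloxy vinylketene deliver exactly this 1,3,5-trioxygenated pattern, so C7 can be fixed beforehand as an aryl/alkyl/alkynyl methine.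
- Forward: cyclobutenone 6 from prenyl bromide and ketene (steps 1–3); ring B from phloroglucinol, prenylated, then joined to C7 by copper-catalysed propargylation (steps 4–10); alkyne to siloxyalkyne (step 11); benzannulation closes ring A (step 12); isobutyryl onto C5′ by ortho-lithiation, 2-methylbutanoyl onto C1 by bromination, esterification and anionic Fries shift (steps 13–16); acetals and silyl ethers off (steps 17, 18).
- Ring B carries no ketone through steps 11 and 12, because the siloxyalkyne has to be made from a lithium acetylide, which an enolisable aryl ketone would not survive.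
- Stereochemistry: C7 is set in step 9 by the chiral ligand on copper and is not deprotonated or ionised afterwards. The acyl α-carbon is bought as (R)-2-methylbutanoic acid and moved in without base-mediated enolisation.

Key step: step 12

**Remarks**

Labels: ring A = C1–C6 (C1 acyl, C3 prenyl, C5 on C7); C7 = bridging methine; ring B = C1′–C6′ (C1′ on C7, C3′ prenyl, C5′ isobutyryl); prenyl = 3-methylbut-2-en-1-yl, MOM = methoxymethyl, TIPS = triisopropylsilyl.

Assumption: rotation about the C7–aryl bonds is fast at room temperature, so C7 and the acyl α-carbon are the only stereogenic elements; the ligand antipode used in step 9 is the one that gives (S)-16, to be confirmed by correlation.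

**Route**

Step 1
Reactants: 1 prenyl bromide (1-bromo-3-methylbut-2-ene)
Product: 2 5-methylhex-4-en-1-yne
Conditions: HC≡CMgBr (1.3 equiv), CuCl (5 mol %), THF, 0 to 40 °C
Reagents that add atoms: ethynylmagnesium bromide, C#C[Mg]Br
Why: Copper-catalysed coupling of an alkynyl Grignard reagent with an allylic bromide; attack at the unhindered primary carbon of the prenyl unit should give the skipped enyne, which is purified by distillation.

Step 2
Reactants: 2 5-methylhex-4-en-1-yne
Product: 5 triisopropyl[(5-methylhex-4-en-1-yn-1-yl)oxy]silane, via lithium acetylide 3 (not isolated), via lithium ynolate 4 (not isolated)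
Conditions: n-BuLi (1.0 equiv), THF, −78 °C; t-BuOOLi (from t-BuOOH and LiN(SiMe3)2), −78 to 0 °C; TIPSOTf, −78 to 0 °C
Reagents that add atoms: tert-butyl hydroperoxide, CC(C)(C)OO; triisopropylsilyl trifluoromethanesulfonate, CC(C)[Si](C(C)C)(C(C)C)OS(=O)(=O)C(F)(F)F
Why: Oxidation of a lithium acetylide by lithium tert-butyl peroxide (oxygen transfer to carbon) gives the ynolate, which the bulky silyl triflate caps on oxygen; this is the standard acetylide-oxidation route to siloxyalkynes.

Step 3
Reactants: 5 triisopropyl[(5-methylhex-4-en-1-yn-1-yl)oxy]silane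
Product: 6 2-prenyl-3-(triisopropylsilyloxy)cyclobut-2-en-1-one
Conditions: ketene (gas, excess, passed in from a generator), CH2Cl2, 0 °C to rt
Reagents that add atoms: ketene, C=C=O
Why: Ketene–ynol ether (2+2) cycloaddition; the alkyne carbon remote from oxygen is the nucleophile and bonds to the ketene carbonyl carbon, so prenyl ends on C2 and the siloxy group on C3 of the cyclobutenone.

Step 4
Reactants: 7 6-methylheptanal
Product: 8 8-methylnon-1-yn-3-ol (racemic)
Conditions: HC≡CMgBr, THF, 0 °C; aq. NH4Cl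
Reagents that add atoms: ethynylmagnesium bromide, C#C[Mg]Br
Why: Grignard addition of an acetylide to an aldehyde; the racemate suffices because this centre is flattened in the allenylidene intermediate of step 9.

Step 5
Reactants: 8 8-methylnon-1-yn-3-ol (racemic)
Product: 9 8-methylnon-1-yn-3-yl pentafluorobenzoate (racemic)
Conditions: C6F5COCl, Et3N, DMAP (cat.), CH2Cl2, 0 °C
Reagents that add atoms: pentafluorobenzoyl chloride, O=C(Cl)c1c(F)c(F)c(F)c(F)c1F
Why: Acylation of a secondary alcohol; the electron-poor benzoate is chosen over acetate because alkyl-substituted propargylic esters ionise sluggishly at copper.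

Step 6
Reactants: 10 phloroglucinol
Product: 11 3,5-bis(methoxymethoxy)phenol
Conditions: NaH (2.0 equiv), MOMCl (2.0 equiv), DMF, 0 °C to rt
Reagents that add atoms: chloromethyl methyl ether, COCCl
Why: Williamson-type O-alkylation of the phenoxide with a limiting amount of the chloromethyl ether; the symmetric bis-ether is separated by chromatography from mono- and tris-ether.

Step 7
Reactants: 11 3,5-bis(methoxymethoxy)phenol
Product: 12 [3,5-bis(methoxymethoxy)phenoxy]triisopropylsilane
Conditions: TIPSCl, imidazole, DMF, rt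
Reagents that add atoms: triisopropylsilyl chloride, CC(C)[Si](Cl)(C(C)C)C(C)C
Why: Silylation of the phenol masks the acidic hydrogen for the lithiation that follows and, being bulky, should resist attack by n-BuLi.

Step 8
Reactants: 12 [3,5-bis(methoxymethoxy)phenoxy]triisopropylsilane; 1 prenyl bromide
Product: 15 3,5-bis(methoxymethoxy)-4-prenylphenol, via aryllithium 13 (not isolated), via prenylated silyl ether 14 (not isolated)
Conditions: n-BuLi, THF, 0 °C; CuI (10 mol %), 1, −78 °C to rt; then TBAF, rt; aq. NH4Cl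
Reagents that add atoms: none
Why: Directed ortho-metalation at the carbon flanked by both acetal oxygens, copper-assisted allylation of the aryllithium, then fluoride cleavage of the aryl silyl ether in the same flask; the phenol obtained has two equivalent ortho C–H positions.

Step 9
Reactants: 15 3,5-bis(methoxymethoxy)-4-prenylphenol; 9 8-methylnon-1-yn-3-yl pentafluorobenzoate (racemic)
Product: 16 3,5-bis(methoxymethoxy)-4-prenyl-2-[(3S)-8-methylnon-1-yn-3-yl]phenol
Conditions: Cu(MeCN)4BF4 (5 mol %), chiral tridentate P,N,N ketimine ligand (5.5 mol %), i-Pr2NEt (1.2 equiv), MeOH, −20 °C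
Reagents that add atoms: none
Why: Copper-catalysed enantioselective propargylic substitution of Friedel–Crafts type through an allenylidene intermediate (Cu=C=C=CHR): the phenoxide of 15 attacks the γ-carbon with either of its two equivalent ortho carbons, and the chiral ligand on copper shields one face so that the (S) centre at C7 should form from the racemic ester.

Step 10
Reactants: 16 3,5-bis(methoxymethoxy)-4-prenyl-2-[(3S)-8-methylnon-1-yn-3-yl]phenol
Product: 17 1,3,5-tris(methoxymethoxy)-2-prenyl-4-[(3S)-8-methylnon-1-yn-3-yl]benzene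
Conditions: MOMCl, i-Pr2NEt, CH2Cl2, 0 °C to rt
Reagents that add atoms: chloromethyl methyl ether, COCCl
Why: Acetal protection of the remaining phenol under a mild amine base removes the OH that could add to the alkyne and leaves C5′–H as the only aromatic hydrogen of ring B.

Step 11
Reactants: 17 1,3,5-tris(methoxymethoxy)-2-prenyl-4-[(3S)-8-methylnon-1-yn-3-yl]benzene
Product: 20 triisopropyl({(3S)-8-methyl-3-[2,4,6-tris(methoxymethoxy)-3-prenylphenyl]non-1-yn-1-yl}oxy)silane, via lithium acetylide 18 (not isolated), via lithium ynolate 19 (not isolated)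
Conditions: n-BuLi (1.0 equiv), THF, −78 °C; t-BuOOLi (from t-BuOOH and LiN(SiMe3)2), −78 to 0 °C; TIPSOTf, −78 to 0 °C; rapid filtration through Et3N-deactivated silica
Reagents that add atoms: tert-butyl hydroperoxide, CC(C)(C)OO; triisopropylsilyl trifluoromethanesulfonate, CC(C)[Si](C(C)C)(C(C)C)OS(=O)(=O)C(F)(F)F
Why: The same acetylide oxidation and O-silylation as in step 2; one equivalent of base at −78 °C removes only the alkyne hydrogen, so the benzylic and propargylic C7–H is untouched and the configuration should be kept.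

Step 12
Reactants: 20 triisopropyl({(3S)-8-methyl-3-[2,4,6-tris(methoxymethoxy)-3-prenylphenyl]non-1-yn-1-yl}oxy)silane; 6 2-prenyl-3-(triisopropylsilyloxy)cyclobut-2-en-1-one
Product: 25 2-{(1R)-6-methyl-1-[2,4,6-tris(methoxymethoxy)-3-prenylphenyl]heptyl}-4-prenyl-3,5-bis(triisopropylsilyloxy)phenol, via vinylketene 21 (not isolated), via 4-vinylcyclobutenone 22 (not isolated), via dienylketene 23 (not isolated), via cyclohexadienone 24 (not isolated)
Conditions: 6 (1.5 equiv), toluene, 80 °C then 110 °C
Reagents that add atoms: none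
Why: Danheiser benzannulation: 6 opens thermally (4π electrocyclic) to vinylketene 21, which takes up siloxyalkyne 20 in a (2+2) cycloaddition that forms C5–C6 and C3–C4 and gives 4-vinylcyclobutenone 22; a second 4π opening gives dienylketene 23, whose 6π electrocyclisation forms C1–C6, and dienone 24 tautomerises to phenol 25. The closest known reaction type is the thermal benzannulation of siloxyalkynes with cyclobutenones to resorcinol monosilyl ethers, extended here by a 3-siloxy group on the cyclobutenone so that the third oxygen arrives as well. Ring A is the only ring closed, and it closes by the 6π electrocyclisation of the ketene carbon (C6) onto the methylene terminus (C1) of the dienylketene. No stereocentre is created: the quaternary carbon of 22 is lost again on ring opening, and C7 is a spectator under neutral thermal conditions that neither deprotonate nor ionise it. The selectivity needed is the orientation of the (2+2) step, and the polarised siloxyalkyne secures it, since its carbon remote from oxygen (C5, carrying C7) is the nucleophile that bonds to the ketene carbonyl carbon, which places OH and OTIPS on either side of C5 and prenyl between the two siloxy carbons. The hindered position of the new OH next to C5 should limit its trapping by vinylketene, and the modest excess of 6 covers the rest.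

Step 13
Reactants: 25 2-{(1R)-6-methyl-1-[2,4,6-tris(methoxymethoxy)-3-prenylphenyl]heptyl}-4-prenyl-3,5-bis(triisopropylsilyloxy)phenol
Product: 27 2-{(1R)-6-methyl-1-[2,4,6-tris(methoxymethoxy)-3-(2-methylpropanoyl)-5-prenylphenyl]heptyl}-4-prenyl-3,5-bis(triisopropylsilyloxy)phenol, via dilithio species 26 (not isolated)
Conditions: n-BuLi (2.2 equiv), THF, −78 to 0 °C; i-PrC(O)N(OMe)Me, −78 °C to rt; aq. NH4Cl
Reagents that add atoms: N-methoxy-N,2-dimethylpropanamide, CC(C)C(=O)N(C)OC
Why: Directed ortho-metalation followed by Weinreb ketone synthesis: after the phenol is deprotonated, C5′–H (the only aromatic hydrogen between two acetal oxygens) is lithiated and the aryllithium is acylated by the N-methoxy-N-methylamide, whose chelated adduct cannot add a second time.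

Step 14
Reactants: 28 (R)-2-methylbutanoic acid
Product: 29 (R)-2-methylbutanoyl chloride
Conditions: (COCl)2, DMF (cat.), CH2Cl2, 0 °C to rt; volatiles removed, used as a CH2Cl2 solution
Reagents that add atoms: oxalyl chloride, O=C(Cl)C(=O)Cl
Why: Acid chloride formation through a chloroiminium (Vilsmeier-type) activator in the absence of base, so the α-centre is not enolised.

Step 15
Reactants: 27 2-{(1R)-6-methyl-1-[2,4,6-tris(methoxymethoxy)-3-(2-methylpropanoyl)-5-prenylphenyl]heptyl}-4-prenyl-3,5-bis(triisopropylsilyloxy)phenol; 29 (R)-2-methylbutanoyl chloride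
Product: 31 (2R)-2-methylbutanoate ester of the C1-brominated phenol, via bromophenol 30 (not isolated)
Conditions: NBS (1.0 equiv), CH2Cl2, −78 °C; then pyridine, DMAP (cat.), 29, −78 °C to rt
Reagents that add atoms: N-bromosuccinimide, O=C1CCC(=O)N1Br
Why: Electrophilic aromatic bromination of the activated phenol at C1, its only free ring position, should be much faster at −78 °C than attack on the trisubstituted alkenes, and the hindered bromophenol is then O-acylated under pyridine/DMAP, a base too weak to turn 29 into a ketene.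

Step 16
Reactants: 31 (2R)-2-methylbutanoate ester of the C1-brominated phenol
Product: 33 (2R)-1-[2-hydroxy-3-{(1R)-6-methyl-1-[2,4,6-tris(methoxymethoxy)-3-(2-methylpropanoyl)-5-prenylphenyl]heptyl}-5-prenyl-4,6-bis(triisopropylsilyloxy)phenyl]-2-methylbutan-1-one, via aryllithium 32 (not isolated)
Conditions: t-BuLi (2.0 equiv), THF, −95 °C; aq. NH4Cl
Reagents that add atoms: none
Why: Anionic Fries rearrangement triggered by bromine–lithium exchange: the C1 aryllithium attacks the neighbouring ester carbonyl in an intramolecular 1,3 O-to-C acyl shift that should outrun intermolecular addition of t-BuLi to the twisted, doubly ortho-substituted ring B ketone, and the lithium phenoxide formed leaves no base to epimerise the acyl α-centre.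

Step 17
Reactants: 33 (2R)-1-[2-hydroxy-3-{(1R)-6-methyl-1-[2,4,6-tris(methoxymethoxy)-3-(2-methylpropanoyl)-5-prenylphenyl]heptyl}-5-prenyl-4,6-bis(triisopropylsilyloxy)phenyl]-2-methylbutan-1-one
Product: 34 (2R)-1-[2-hydroxy-3-{(1R)-6-methyl-1-[2,4,6-trihydroxy-3-(2-methylpropanoyl)-5-prenylphenyl]heptyl}-5-prenyl-4,6-bis(triisopropylsilyloxy)phenyl]-2-methylbutan-1-one
Conditions: HCl (3 M aq.), MeOH, rt
Reagents that add atoms: none
Why: Acid-catalysed cleavage of the three aryl methoxymethyl acetals (transacetalisation to methanol); the ring A prenyl group is still flanked by silyl ethers and the ring B prenyl group sits on a ring deactivated by its acyl group, which should hold back acid-induced chroman formation.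

Step 18
Reactants: 34 (2R)-1-[2-hydroxy-3-{(1R)-6-methyl-1-[2,4,6-trihydroxy-3-(2-methylpropanoyl)-5-prenylphenyl]heptyl}-5-prenyl-4,6-bis(triisopropylsilyloxy)phenyl]-2-methylbutan-1-one
Product: 35 CNP0279787.1, (2R)-1-[2,4,6-trihydroxy-3-{(1R)-6-methyl-1-[2,4,6-trihydroxy-3-(2-methylpropanoyl)-5-prenylphenyl]heptyl}-5-prenylphenyl]-2-methylbutan-1-one
Conditions: TBAF, AcOH, THF, 0 °C
Reagents that add atoms: none
Why: Fluoride cleavage of the two aryl silyl ethers, buffered with acetic acid so that the hexaphenol never meets free base, which protects C7 (retro-Friedel–Crafts scrambling through a quinone methide) and the acyl α-centre (enolisation).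

**Compound list**

1 | prenyl bromide (1-bromo-3-methylbut-2-ene) | CC(C)=CCBr | starting material
2 | 5-methylhex-4-en-1-yne | C#CCC=C(C)C | intermediate
3 | (5-methylhex-4-en-1-yn-1-yl)lithium | [Li]C#CCC=C(C)C | intermediate
4 | lithium 5-methylhex-4-en-1-yn-1-olate | [Li]OC#CCC=C(C)C | intermediate
5 | triisopropyl[(5-methylhex-4-en-1-yn-1-yl)oxy]silane | CC(C)=CCC#CO[Si](C(C)C)(C(C)C)C(C)C | intermediate
6 | 2-(3-methylbut-2-en-1-yl)-3-(triisopropylsilyloxy)cyclobut-2-en-1-one | O=C1CC(O[Si](C(C)C)(C(C)C)C(C)C)=C1CC=C(C)C | intermediate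
7 | 6-methylheptanal | CC(C)CCCCC=O | starting material
8 | 8-methylnon-1-yn-3-ol (racemic) | C#CC(O)CCCCC(C)C | intermediate
9 | 8-methylnon-1-yn-3-yl 2,3,4,5,6-pentafluorobenzoate (racemic) | C#CC(CCCCC(C)C)OC(=O)c1c(F)c(F)c(F)c(F)c1F | intermediate
10 | phloroglucinol (benzene-1,3,5-triol) | Oc1cc(O)cc(O)c1 | starting material
11 | 3,5-bis(methoxymethoxy)phenol | COCOc1cc(O)cc(OCOC)c1 | intermediate
12 | [3,5-bis(methoxymethoxy)phenoxy]triisopropylsilane | COCOc1cc(O[Si](C(C)C)(C(C)C)C(C)C)cc(OCOC)c1 | intermediate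
13 | [2,6-bis(methoxymethoxy)-4-(triisopropylsilyloxy)phenyl]lithium | [Li]c1c(OCOC)cc(O[Si](C(C)C)(C(C)C)C(C)C)cc1OCOC | intermediate
14 | [3,5-bis(methoxymethoxy)-4-(3-methylbut-2-en-1-yl)phenoxy]triisopropylsilane | CC(C)=CCc1c(OCOC)cc(O[Si](C(C)C)(C(C)C)C(C)C)cc1OCOC | intermediate
15 | 3,5-bis(methoxymethoxy)-4-(3-methylbut-2-en-1-yl)phenol | CC(C)=CCc1c(OCOC)cc(O)cc1OCOC | intermediate
16 | 3,5-bis(methoxymethoxy)-4-(3-methylbut-2-en-1-yl)-2-[(3S)-8-methylnon-1-yn-3-yl]phenol | C#C[C@H](CCCCC(C)C)c1c(O)cc(OCOC)c(CC=C(C)C)c1OCOC | intermediate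
17 | 1,3,5-tris(methoxymethoxy)-2-(3-methylbut-2-en-1-yl)-4-[(3S)-8-methylnon-1-yn-3-yl]benzene | C#C[C@H](CCCCC(C)C)c1c(OCOC)cc(OCOC)c(CC=C(C)C)c1OCOC | intermediate
18 | {(3S)-8-methyl-3-[2,4,6-tris(methoxymethoxy)-3-prenylphenyl]non-1-yn-1-yl}lithium | [Li]C#C[C@H](CCCCC(C)C)c1c(OCOC)cc(OCOC)c(CC=C(C)C)c1OCOC | intermediate
19 | lithium (3S)-8-methyl-3-[2,4,6-tris(methoxymethoxy)-3-prenylphenyl]non-1-yn-1-olate | [Li]OC#C[C@H](CCCCC(C)C)c1c(OCOC)cc(OCOC)c(CC=C(C)C)c1OCOC | intermediate
20 | triisopropyl({(3S)-8-methyl-3-[2,4,6-tris(methoxymethoxy)-3-prenylphenyl]non-1-yn-1-yl}oxy)silane | CC(C)[Si](C(C)C)(C(C)C)OC#C[C@H](CCCCC(C)C)c1c(OCOC)cc(OCOC)c(CC=C(C)C)c1OCOC | intermediate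
21 | 2-prenyl-3-(triisopropylsilyloxy)buta-1,3-dien-1-one (vinylketene) | O=C=C(CC=C(C)C)C(=C)O[Si](C(C)C)(C(C)C)C(C)C | intermediate
22 | 2-{(1R)-6-methyl-1-[2,4,6-tris(methoxymethoxy)-3-prenylphenyl]heptyl}-4-prenyl-3-(triisopropylsilyloxy)-4-[1-(triisopropylsilyloxy)vinyl]cyclobut-2-en-1-one (both C4 epimers) | O=C1C([C@H](CCCCC(C)C)c2c(OCOC)cc(OCOC)c(CC=C(C)C)c2OCOC)=C(O[Si](C(C)C)(C(C)C)C(C)C)C1(CC=C(C)C)C(=C)O[Si](C(C)C)(C(C)C)C(C)C | intermediate
23 | (3E)-2-{(1R)-6-methyl-1-[2,4,6-tris(methoxymethoxy)-3-prenylphenyl]heptyl}-4-prenyl-3,5-bis(triisopropylsilyloxy)hexa-1,3,5-trien-1-one (C2 and C5 cis across C3=C4) | O=C=C([C@H](CCCCC(C)C)c1c(OCOC)cc(OCOC)c(CC=C(C)C)c1OCOC)/C(O[Si](C(C)C)(C(C)C)C(C)C)=C(CC=C(C)C)\C(=C)O[Si](C(C)C)(C(C)C)C(C)C | intermediate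
24 | 2-{(1R)-6-methyl-1-[2,4,6-tris(methoxymethoxy)-3-prenylphenyl]heptyl}-4-prenyl-3,5-bis(triisopropylsilyloxy)cyclohexa-2,4-dien-1-one | O=C1CC(O[Si](C(C)C)(C(C)C)C(C)C)=C(CC=C(C)C)C(O[Si](C(C)C)(C(C)C)C(C)C)=C1[C@H](CCCCC(C)C)c1c(OCOC)cc(OCOC)c(CC=C(C)C)c1OCOC | intermediate
25 | 2-{(1R)-6-methyl-1-[2,4,6-tris(methoxymethoxy)-3-prenylphenyl]heptyl}-4-prenyl-3,5-bis(triisopropylsilyloxy)phenol | Oc1cc(O[Si](C(C)C)(C(C)C)C(C)C)c(CC=C(C)C)c(O[Si](C(C)C)(C(C)C)C(C)C)c1[C@H](CCCCC(C)C)c1c(OCOC)cc(OCOC)c(CC=C(C)C)c1OCOC | intermediate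
26 | O,C5′-dilithio derivative of 25 (lithium phenoxide on ring A, aryllithium at C5′ of ring B) | [Li]Oc1cc(O[Si](C(C)C)(C(C)C)C(C)C)c(CC=C(C)C)c(O[Si](C(C)C)(C(C)C)C(C)C)c1[C@H](CCCCC(C)C)c1c(OCOC)c([Li])c(OCOC)c(CC=C(C)C)c1OCOC | intermediate
27 | 2-{(1R)-6-methyl-1-[2,4,6-tris(methoxymethoxy)-3-(2-methylpropanoyl)-5-prenylphenyl]heptyl}-4-prenyl-3,5-bis(triisopropylsilyloxy)phenol | Oc1cc(O[Si](C(C)C)(C(C)C)C(C)C)c(CC=C(C)C)c(O[Si](C(C)C)(C(C)C)C(C)C)c1[C@H](CCCCC(C)C)c1c(OCOC)c(C(=O)C(C)C)c(OCOC)c(CC=C(C)C)c1OCOC | intermediate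
28 | (2R)-2-methylbutanoic acid | CC[C@@H](C)C(=O)O | starting material
29 | (2R)-2-methylbutanoyl chloride | CC[C@@H](C)C(=O)Cl | intermediate
30 | 6-bromo-2-{(1R)-6-methyl-1-[2,4,6-tris(methoxymethoxy)-3-(2-methylpropanoyl)-5-prenylphenyl]heptyl}-4-prenyl-3,5-bis(triisopropylsilyloxy)phenol (bromine on C1 of ring A) | Oc1c(Br)c(O[Si](C(C)C)(C(C)C)C(C)C)c(CC=C(C)C)c(O[Si](C(C)C)(C(C)C)C(C)C)c1[C@H](CCCCC(C)C)c1c(OCOC)c(C(=O)C(C)C)c(OCOC)c(CC=C(C)C)c1OCOC | intermediate
31 | (2R)-2-methylbutanoate ester of 30 (ester on the C6 oxygen, bromine on C1) | CC[C@@H](C)C(=O)Oc1c(Br)c(O[Si](C(C)C)(C(C)C)C(C)C)c(CC=C(C)C)c(O[Si](C(C)C)(C(C)C)C(C)C)c1[C@H](CCCCC(C)C)c1c(OCOC)c(C(=O)C(C)C)c(OCOC)c(CC=C(C)C)c1OCOC | intermediate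
32 | C1-lithio analogue of 31 (lithium in place of bromine) | CC[C@@H](C)C(=O)Oc1c([Li])c(O[Si](C(C)C)(C(C)C)C(C)C)c(CC=C(C)C)c(O[Si](C(C)C)(C(C)C)C(C)C)c1[C@H](CCCCC(C)C)c1c(OCOC)c(C(=O)C(C)C)c(OCOC)c(CC=C(C)C)c1OCOC | intermediate
33 | (2R)-1-[2-hydroxy-3-{(1R)-6-methyl-1-[2,4,6-tris(methoxymethoxy)-3-(2-methylpropanoyl)-5-prenylphenyl]heptyl}-5-prenyl-4,6-bis(triisopropylsilyloxy)phenyl]-2-methylbutan-1-one | CC[C@@H](C)C(=O)c1c(O[Si](C(C)C)(C(C)C)C(C)C)c(CC=C(C)C)c(O[Si](C(C)C)(C(C)C)C(C)C)c([C@H](CCCCC(C)C)c2c(OCOC)c(CC=C(C)C)c(OCOC)c(C(=O)C(C)C)c2OCOC)c1O | intermediate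
34 | (2R)-1-[2-hydroxy-3-{(1R)-6-methyl-1-[2,4,6-trihydroxy-3-(2-methylpropanoyl)-5-prenylphenyl]heptyl}-5-prenyl-4,6-bis(triisopropylsilyloxy)phenyl]-2-methylbutan-1-one | CC[C@@H](C)C(=O)c1c(O[Si](C(C)C)(C(C)C)C(C)C)c(CC=C(C)C)c(O[Si](C(C)C)(C(C)C)C(C)C)c([C@H](CCCCC(C)C)c2c(O)c(CC=C(C)C)c(O)c(C(=O)C(C)C)c2O)c1O | intermediate
35 | CNP0279787.1, (2R)-1-[2,4,6-trihydroxy-3-{(1R)-6-methyl-1-[2,4,6-trihydroxy-3-(2-methylpropanoyl)-5-prenylphenyl]heptyl}-5-prenylphenyl]-2-methylbutan-1-one | CC[C@@H](C)C(=O)c1c(O)c(CC=C(C)C)c(O)c([C@H](CCCCC(C)C)c2c(O)c(CC=C(C)C)c(O)c(C(=O)C(C)C)c2O)c1O | target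

**Step count and risks**

Total step count: 18. Longest linear sequence: 12 steps (6–13 and 15–18, from phloroglucinol).

Steps most likely to fail:

1. Step 9. Facial discrimination may be weak at an allenylidene that carries only an alkyl chain, since such ligands are tuned for aryl-substituted substrates; this would erode the enantiomeric purity of C7. Fallback: give up catalyst control of C7. Setting out from 15 and 9, the coupling is run with the same copper salt and the racemic form of the ligand to give racemic 3,5-bis(methoxymethoxy)-4-prenyl-2-(8-methylnon-1-yn-3-yl)phenol F1. F1 is resolved by preparative chromatography on a cellulose-based chiral stationary phase; the (R) enantiomer F2 is set aside, and the (S) enantiomer re-enters the route as 16.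

2. Step 16. Bromine–lithium exchange may be outrun by addition of t-BuLi to the ring B ketone or to the ester carbonyl, or the aryllithium may suffer O-to-C silyl migration from the neighbouring silyl ether before the acyl group shifts. Fallback: a route to 33 with neither bromide nor organolithium, which also bypasses step 15. Setting out from 27, EtMgBr in Et2O gives the bromomagnesium phenolate of 27 F3. After exchange of the solvent for toluene, 29 is added, and metal-template ortho C-acylation through magnesium-bound acyl chloride should deliver the acyl group to C1, the only free ortho position, returning to the route at 33.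

3. Step 13. Acyl transfer from the branched amide to the doubly ortho-substituted aryllithium may be slow, so that proton return (from the amide α-hydrogen or an allylic CH2) regenerates 25. Fallback: lower the oxidation level of the electrophile. Setting out from 25, the dilithio species 26 is formed as before and trapped with the smaller and more electrophilic isobutyraldehyde to give the C5′ 1-hydroxy-2-methylpropyl carbinol F4 (both carbinol epimers). Oxidation of this benzylic alcohol with MnO2 in CH2Cl2 returns to the route at 27.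

**Further compounds**

F1 | step 9 | racemic 3,5-bis(methoxymethoxy)-4-prenyl-2-(8-methylnon-1-yn-3-yl)phenol | C#CC(CCCCC(C)C)c1c(O)cc(OCOC)c(CC=C(C)C)c1OCOC
F2 | step 9 | 3,5-bis(methoxymethoxy)-4-prenyl-2-[(3R)-8-methylnon-1-yn-3-yl]phenol | C#C[C@@H](CCCCC(C)C)c1c(O)cc(OCOC)c(CC=C(C)C)c1OCOC
F3 | step 16 | bromomagnesium phenolate of 27 | Br[Mg]Oc1cc(O[Si](C(C)C)(C(C)C)C(C)C)c(CC=C(C)C)c(O[Si](C(C)C)(C(C)C)C(C)C)c1[C@H](CCCCC(C)C)c1c(OCOC)c(C(=O)C(C)C)c(OCOC)c(CC=C(C)C)c1OCOC
F4 | step 13 | 2-{(1R)-1-[3-(1-hydroxy-2-methylpropyl)-2,4,6-tris(methoxymethoxy)-5-prenylphenyl]-6-methylheptyl}-4-prenyl-3,5-bis(triisopropylsilyloxy)phenol (carbinol epimers) | Oc1cc(O[Si](C(C)C)(C(C)C)C(C)C)c(CC=C(C)C)c(O[Si](C(C)C)(C(C)C)C(C)C)c1[C@H](CCCCC(C)C)c1c(OCOC)c(C(O)C(C)C)c(OCOC)c(CC=C(C)C)c1OCOC
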